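## Retrosynthetic overview

1. The last disconnection is the aryl C–C(=O) bond ortho to the phenol. It is made by a photochemical 1,3-acyl shift (photo-Fries) of the matching aryl 3-methylbut-2-enoate, which also unveils the phenol, so the senecioyl group masks the phenol until the end.
2. The benzylic ester comes from a three-component union of the benzylic alcohol, CO and (Z)-3-iodobut-2-enyl acetate (palladium-catalysed carbonylative esterification). The Z geometry is stored in the vinyl iodide.
3. The aryl ester alcohol comes from phenol-selective acylation of bought (S)-4-(1-hydroxyethyl)phenol. This is the only source of chirality, and no later step breaks a bond at that carbon.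
4. The vinyl iodide comes from trans-hydroalumination/iodination of but-2-yn-1-ol, then acetylation.
5. No ring is formed; the benzene ring is bought.

Assumption: (S)-4-(1-hydroxyethyl)phenol 1 is bought as a single enantiomer (≥98 % ee, catalogue building block). All other inputs are achiral bulk chemicals.

## Route

Step 1
Reactants: 1 (S)-4-(1-hydroxyethyl)phenol; 2 3-methylbut-2-enoyl chloride
Product: 4 (S)-4-(1-hydroxyethyl)phenyl 3-methylbut-2-enoate, via potassium phenolate 3 (not isolated)
Conditions: K2CO3 (1.1 equiv), acetone, 0 °C, 2 h
Reagents that add atoms: none
Why: This is a phenolate O-acylation (Schotten–Baumann-type acyl substitution) in which K2CO3 deprotonates only the phenol (pKa about 10 against about 15 for the benzylic OH), phenolate 3 attacks 2 faster than the base can turn 2 into the vinylketene that would give deconjugated ester, and no bond at the stereocentre is touched, so the bought S configuration is kept.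

Step 2
Reactants: 5 but-2-yn-1-ol
Product: 7 (Z)-3-iodobut-2-en-1-ol, via cyclic vinylaluminate 6 (not isolated)
Conditions: NaAlH2(OCH2CH2OMe)2 (1.4 equiv), THF, 0 °C to rt; then I2 (1.6 equiv), −78 to 0 °C; aq. Na2S2O3 / KNaC4H4O6
Reagents that add atoms: iodine, II
Why: This is a hydroxyl-directed trans-hydroalumination followed by iodinolysis, in which the aluminium alkoxide delivers hydride to C2 to give the five-membered aluminate 6 with Al on C3 cis to CH2O, and I2 cleaves the C–Al bond with retention, which fixes the Z alkene without forming a stereocentre.

Step 3
Reactants: 7 (Z)-3-iodobut-2-en-1-ol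
Product: 8 (Z)-3-iodobut-2-en-1-yl acetate
Conditions: Ac2O, pyridine, DMAP (cat.), CH2Cl2, 0 °C to rt
Reagents that add atoms: acetic anhydride, CC(=O)OC(C)=O
Why: This is a DMAP-catalysed O-acetylation of a primary allylic alcohol, which leaves the vinyl iodide and the alkene geometry untouched.

Step 4
Reactants: 4 (S)-4-(1-hydroxyethyl)phenyl 3-methylbut-2-enoate; 8 (Z)-3-iodobut-2-en-1-yl acetate (1.5 equiv)
Product: 10 (1S)-1-{4-[(3-methylbut-2-enoyl)oxy]phenyl}ethyl (2Z)-4-acetoxy-2-methylbut-2-enoate, via acylpalladium iodide 9 (not isolated)
Conditions: CO (1 atm), Pd(OAc)2 (5 mol %), Xantphos (6 mol %), Et3N (2 equiv), 4 Å MS, toluene, 50 °C, dark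
Reagents that add atoms: carbon monoxide, [C-]#[O+]
Why: This is a palladium-catalysed carbonylative esterification (alkoxycarbonylation of a vinyl iodide) in which zerovalent palladium inserts into the C–I bond of 8 with retention far faster than it ionises the allylic acetate, CO insertion gives 9, and alcoholysis by the O–H of 4 closes the ester without any DMAP-activated angelic acid derivative (so no Z-to-E leak) and without breaking the benzylic C–O bond, so S is retained.

Step 5
Reactants: 10 (1S)-1-{4-[(3-methylbut-2-enoyl)oxy]phenyl}ethyl (2Z)-4-acetoxy-2-methylbut-2-enoate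
Product: 13 (1S)-1-[4-hydroxy-3-(3-methylbut-2-enoyl)phenyl]ethyl (2Z)-4-acetoxy-2-methylbut-2-enoate (target), via caged radical pair 11 (not isolated), via ortho-acyl cyclohexadienone 12 (not isolated)
Conditions: hν (275 nm LED), degassed cyclohexane (4 mM), FEP flow coil, 15 °C, stopped at about 85 % conversion
Reagents that add atoms: none
Why: Proposed new method: a late-stage, site-selective photo-Fries 1,3-acyl shift on a substrate type where it has not been shown, because the excited arene carries both the aryl enoate and a photolabile 1-arylethyl ester next to a Z-enoate that isomerises or deconjugates when excited; narrow-band 275 nm light reaches only the arene Lb band (both enoates are nearly transparent there), the S1 state crosses onto the dissociative surface of the ArO–C(=O) bond within picoseconds, orders of magnitude faster than benzylic C–O cleavage or intersystem crossing, pair 11 recombines in the cage at one of the two equivalent ortho carbons (para is blocked) to give 12, which enolises to 13, and 13 shields itself by sub-picosecond excited-state proton transfer in the chelated o-hydroxyaryl ketone, so neither the benzylic stereocentre (no bond to it is broken) nor the Z alkene is disturbed; the closest known reaction type is the photo-Fries rearrangement of simple aryl 3-methylbut-2-enoates to 2-hydroxyphenyl enones.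

## Compound list

1 | (S)-4-(1-hydroxyethyl)phenol | O[C@@H](C)c1ccc(O)cc1 | starting material
2 | 3-methylbut-2-enoyl chloride (senecioyl chloride) | CC(C)=CC(=O)Cl | starting material
3 | potassium 4-[(1S)-1-hydroxyethyl]phenolate (formed in the flask) | O[C@@H](C)c1ccc([O-])cc1.[K+] | intermediate
4 | (S)-4-(1-hydroxyethyl)phenyl 3-methylbut-2-enoate | O[C@@H](C)c1ccc(OC(=O)C=C(C)C)cc1 | intermediate
5 | but-2-yn-1-ol | CC#CCO | starting material
6 | sodium cyclic alkenyl(alkoxy)aluminate: five-membered O–Al–C(CH3)=CH–CH2 ring, two 2-methoxyethoxy groups on Al (formed in the flask) | CC1=CCO[Al-]1(OCCOC)OCCOC.[Na+] | intermediate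
7 | (Z)-3-iodobut-2-en-1-ol | OC/C=C(/C)I | intermediate
8 | (Z)-3-iodobut-2-en-1-yl acetate | CC(=O)OC/C=C(/C)I | intermediate
9 | (Z)-4-acetoxy-2-methylbut-2-enoylpalladium iodide, divalent palladium, Xantphos ligand not drawn (formed in the flask) | CC(=O)OC/C=C(/C)C(=O)[Pd]I | intermediate
10 | (1S)-1-{4-[(3-methylbut-2-enoyl)oxy]phenyl}ethyl (2Z)-4-acetoxy-2-methylbut-2-enoate | CC(=O)OC/C=C(/C)C(=O)O[C@@H](C)c1ccc(OC(=O)C=C(C)C)cc1 | intermediate
11 | geminate pair of the 4-substituted phenoxyl radical and the 3-methylbut-2-enoyl radical in the solvent cage (formed in the flask) | CC(=O)OC/C=C(/C)C(=O)O[C@@H](C)c1ccc([O])cc1.CC(C)=C[C]=O | intermediate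
12 | (1S)-1-[5-(3-methylbut-2-enoyl)-4-oxocyclohexa-1,5-dien-1-yl]ethyl (2Z)-4-acetoxy-2-methylbut-2-enoate, both epimers at the transient ring sp3 carbon (formed in the flask) | CC(=O)OC/C=C(/C)C(=O)O[C@@H](C)C1=CC(C(=O)C=C(C)C)C(=O)C=C1 | intermediate
13 | (1S)-1-[4-hydroxy-3-(3-methylbut-2-enoyl)phenyl]ethyl (2Z)-4-acetoxy-2-methylbut-2-enoate | CC(=O)OC/C=C(/C)C(=O)O[C@@H](C)c1ccc(O)c(C(=O)C=C(C)C)c1 | target

## Step count and risks

Total step count: 5.
Longest linear sequence: 4 steps (5 → 7 → 8 → 10 → 13). The chiral material 1 goes through 3 steps.

Steps most likely to fail: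

**Step 5 (the proposed new step).**
- Risks: competing photolysis of the benzylic ester with loss of ee; Z-to-E isomerisation or deconjugation of the acetoxyangelate; cage escape to the free phenol; a strong inner-filter effect from 13; and slow closure of 13 to the 2,2-dimethylchromanone on over-irradiation.
- The fallback uses known chemistry. It sets out from 4 and comes back to the route at 13.
- Compound 4 is a plain 4-alkylphenyl senecioate with no photolabile ester and no Z-enoate, so it belongs to the long-established photo-Fries substrate class. Irradiation (254 nm low-pressure Hg lamp, cyclohexane) gives 1-{2-hydroxy-5-[(1S)-1-hydroxyethyl]phenyl}-3-methylbut-2-en-1-one F1.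
- The carbonylative esterification of step 4 is then run on F1 with 8 and CO. The phenol of F1 is locked in a six-membered hydrogen bond to the ketone and flanked by the acyl group, so it is expected to be less reactive than the benzylic OH (expected reactivity order: free phenol > secondary benzylic alcohol > chelated ortho-acyl phenol). This gives 13 directly.

**Step 4.**
- Risks: slow alcoholysis of 9 by a stoichiometric secondary alcohol; ionisation of the allylic acetate by zerovalent palladium; and loss of 9 to 3-methylfuran-2(5H)-one through participation of the cis acetate.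
- The fallback sets out from 4 and comes back at 10. It builds the Z alkene on the ester instead of carrying it in.
- Compound 4 is coupled with bought 2-[bis(2,2,2-trifluoroethoxy)phosphoryl]propanoic acid (DCC, CH2Cl2, 0 °C). This gives (1S)-1-{4-[(3-methylbut-2-enoyl)oxy]phenyl}ethyl 2-[bis(2,2,2-trifluoroethoxy)phosphoryl]propanoate F2, as both epimers at the phosphorus-bearing carbon.
- A Still–Gennari olefination of F2 with 2-oxoethyl acetate (KN(SiMe3)2, 18-crown-6, THF, −78 °C) then gives 10 Z-selectively. No activated Z-acyl species and no palladium are involved.

**Step 1.**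
- Risks: acylation of the benzylic OH as well; deconjugated 3-methylbut-3-enoate formed through the vinylketene from 2; and erosion of ee of 1 through its phenolate and the para-quinone methide.
- The fallback sets out from 1 and comes back at 4. It makes the aryl ester by forming the acyl C–C bond rather than by acyl substitution.
- This is a palladium-catalysed aryloxycarbonylation of bought 1-iodo-2-methylprop-1-ene with CO and 1 (Pd(OAc)2, Xantphos, Et3N, toluene, 50 °C).
- The free, unhindered phenol should bind divalent palladium as phenoxide in preference to the neutral secondary alcohol. No acid chloride, no vinylketene and no stoichiometric phenolate are present, and no new isolable compound is made on the way.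

## Further compounds

F1 | step 5 | 1-{2-hydroxy-5-[(1S)-1-hydroxyethyl]phenyl}-3-methylbut-2-en-1-one | O[C@@H](C)c1ccc(O)c(C(=O)C=C(C)C)c1
F2 | step 4 | (1S)-1-{4-[(3-methylbut-2-enoyl)oxy]phenyl}ethyl 2-[bis(2,2,2-trifluoroethoxy)phosphoryl]propanoate (both epimers at the phosphorus-bearing carbon) | CC(C(=O)O[C@@H](C)c1ccc(OC(=O)C=C(C)C)cc1)P(=O)(OCC(F)(F)F)OCC(F)(F)F
F0 | step 1 | none | none
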